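# Proposed synthesis of hansfordiol D by late-stage catalytic asymmetric methylation

## The problem

Hansfordiol D (16) is a 5-alkylresorcinol: one benzene ring with hydroxyl groups at C1 and C3 and an unbranched seventeen-carbon chain at C5, so no ring has to be built and the whole task is the chain. The chain holds two Z alkenes, C8'=C9' and C11'=C12', separated by the single methylene C10', and ends in a secondary methyl carbinol at C16' of S configuration. That carbinol is the only stereocentre. Three methylene groups (C13' to C15') separate it from the nearer alkene and it is far from the ring, so nothing in the molecule can direct its formation and it can direct nothing else. The skipped diene is the fragile part: the doubly allylic C10'–H bonds are easily abstracted or deprotonated, which leads to conjugation, Z/E scrambling or autoxidation, and the alkenes forbid any late hydrogenolysis. The electron-rich resorcinol is open to oxidation and electrophilic attack, and its acidic phenols must be masked through the organometallic steps by groups that come off without hydrogen, boron halides or strong base. A late catalytic solution is possible because C16' carries the terminal methyl C17'. Cutting C16'–C17' leaves an unbranched aldehyde with no α-substituent and no chelating heteroatom, whose nearest functional group is the C11'=C12' alkene, so a chiral catalyst meets no competing bias.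

## Retrosynthesis

**Phenol unmasking (16 from 15).** The two aryl C–O acetal bonds are cut last. Methoxymethyl ethers are preferred to benzyl ethers (hydrogenolysis would reduce the diene), to methyl ethers (boron tribromide or hot thiolate) and to aryl silyl ethers (which would not survive acetylide and carbonate steps). The forward step needs only dilute acid in methanol, which the secondary carbinol and the Z alkenes should tolerate.

**The stereocentre (15 from 13 and 14).** The C16'–C17' bond is cut. A cut further inside the chain would force the carbinol to be bought as a chiral building block and carried, protected, through acetylide chemistry and semi-hydrogenation. The terminal cut instead removes one carbon and the only stereocentre together, leaving the achiral aldehyde 13 and dimethylzinc (14). The forward reaction must distinguish the two faces of an unbiased aliphatic aldehyde by catalyst alone and must leave the alkenes and acetals alone.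

**Aldehyde and both Z alkenes (13 from 12 from 11).** The aldehyde is traced to the primary alcohol 12, and both alkenes of 12 to the 1,4-diyne 11. No carbon–carbon bond is cut here. The gain is that two geometries become one cis-semi-hydrogenation, and the diyne can be assembled by acetylide chemistry. The forward steps need an oxidation that stops at the aldehyde without acid or metal, and a poisoned catalyst that neither over-reduces nor isomerises.

**The diyne (11 from 9 and 10).** The C10'–C11' bond between the propargylic methylene and the alkyne carbon is cut. This gives the propargylic bromide 9 and commercial hex-5-yn-1-ol (10), which supplies C11'–C16' with the oxygen already at C16'. Cutting C9'–C10' instead would put the propargylic halide on the small fragment and cost steps to prepare it. The forward coupling needs a copper acetylide and a mild base so that the new doubly propargylic methylene is not isomerised.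

**The propargylic carbon (9 from 8 from 5 and 6).** Bromide 9 comes from alcohol 8, and 8 from cutting C7'–C8' into the primary bromide 5 and prop-2-yn-1-ol (6), used as its dilithium salt 7. This is a plain acetylide alkylation at an unhindered primary carbon and needs no protecting group on the propargylic oxygen.

**Arene–chain junction (5 from 2 and 3; 2 from 1).** The bond between ring carbon C5 and C1' is cut into aryl bromide 2 and 7-bromohept-1-ene (3), joined through the borane 4. An olefination at C1'=C2' followed by hydrogenation and bromination would reach the same bromide but with three more operations. The forward reaction needs a coupling that takes the aryl bromide and spares the alkyl bromide. Aryl bromide 2 is the bis-methoxymethyl ether of commercial 5-bromobenzene-1,3-diol (1).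

## Roads not taken

Alternative 1: The arene itself is cut. Opening the ring bond between the chain-bearing carbon and its ester-bearing neighbour unfolds the resorcylate methyl 2,4-dihydroxy-6-[(8Z,11Z,16S)-16-(tert-butyldimethylsilyloxy)heptadeca-8,11-dienyl]benzoate A1 into the acyclic triketo ester methyl (15Z,18Z,23S)-23-(tert-butyldimethylsilyloxy)-3,5,7-trioxotetracosa-15,18-dienoate A2. In the forward key step mild base lets C2 of A2 add to its C7 ketone; loss of water and enolisation then close the benzene ring of A1. The merits are that the 1,3-dioxygen pattern arises from carbonyl chemistry without phenol protection and that the logic follows the biosynthesis. The weak points lie in the precursor: A2 already contains the whole chain, so the skipped diene and a silyl-protected stereocentre from a chiral building block must be in place before the ring exists. Making A2 means acylating a polyanion of a dioxo ester next to a doubly allylic methylene. Such polycarbonyl chains also close to 4-hydroxypyranones or, by Claisen condensation, to acylphloroglucinols. A1 still needs ester hydrolysis, decarboxylation and desilylation before the target is reached. In comparison, this road saves the two protecting-group steps on the phenols, which is a real advantage. Against it, the chosen plan buys the ring, makes the chain by selective two-electron bond formations only, and needs no chiral building block.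

Alternative 2: The saturated C4'–C5' bond in the tether is cut, giving two redox-active esters, 1,3-dioxoisoindolin-2-yl 5-[3,5-bis(methoxymethoxy)phenyl]pentanoate A4 and 1,3-dioxoisoindolin-2-yl (5Z,8Z,13S)-13-(tert-butyldimethylsilyloxy)tetradeca-5,8-dienoate A5. In the forward key step A4 and A5 are reduced at a cathode in the presence of NiCl2·6H2O and a terpyridine ligand; both lose CO2 and the two primary alkyl fragments join to give the fully protected coupling product tert-butyl{[(2S,6Z,9Z)-17-[3,5-bis(methoxymethoxy)phenyl]heptadeca-6,9-dien-2-yl]oxy}dimethylsilane A3. Desilylation and acetal cleavage of A3 would then give the target. The merits are that this is the most convergent of the four plans, that A4 and A5 are of similar size and come from stable carboxylic acids, and that the conditions are mild to the acetals and the silyl ether of A3. The weak points are these: two unbiased primary alkyl partners couple statistically, so an excess of A4 and separation of A3 from both homodimers are needed. A5 still requires the same diyne coupling and semi-hydrogenation as the chosen route, plus a purchased stereocentre and a silyl group. The doubly allylic C10'–H bonds are exposed to alkyl radicals and low-valent nickel, which invites hydrogen abstraction and Z/E isomerisation. In comparison, this road is better in convergence and probably in longest linear sequence. The chosen plan sets against this the absence of statistical coupling and of radicals near C10', catalytic creation of the stereocentre, and one protecting-group type fewer. Its linearity costs little because each added fragment is a commercial, unfunctionalised building block.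

Alternative 3: Two ring bonds of the arene are cut, dividing it into a four-carbon and a two-carbon piece, 3-[(8Z,11Z,16S)-16-(tert-butyldimethylsilyloxy)heptadeca-8,11-dien-1-yl]cyclobut-2-en-1-one A7 and (triisopropylsilyloxy)acetylene A8. In the forward key step, a Danheiser-type benzannulation, heating opens A7 to a vinylketene, which adds A8 (ketene carbonyl carbon to the alkyne CH, ketene α-carbon to the oxygenated alkyne carbon). A second ring opening and a 6π electrocyclisation then give the mono-silylated resorcinol 3-[(8Z,11Z,16S)-16-(tert-butyldimethylsilyloxy)heptadeca-8,11-dienyl]-5-(triisopropylsilyloxy)phenol A6. The merits are that the annulation is regiospecific, neutral and metal-free and that A6 is delivered with its two ring oxygens differentiated. The weak points are that the two phenols of the target are equivalent, so the differentiation in A6 is wasted. A7 must carry the finished chain with diene and protected stereocentre and is itself laborious to make. Ketene intermediates heated beside two Z alkenes invite ketene–alkene cycloaddition and thermal isomerisation. A8 is moisture-sensitive, and two silyl removals from A6 follow. In comparison, the final deprotection of A6 would use fluoride and not acid, which is kinder to the diene, and in that respect this road is at least as good. The chosen plan answers with dilute methanolic HCl at room temperature, which skipped dienes should withstand, and is otherwise shorter and rests on a commercial arene.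

Key step: step 8

Assumption: the (1R,2R)-bis(triflamide) ligand is taken to direct methyl to the Si face of the aldehyde, as it directs ethyl in additions of Et2Zn to simple aldehydes; should the opposite sense be found, the (1S,2S) ligand is used with nothing else changed.

## Route

Step 1
Reactants: 1 5-bromobenzene-1,3-diol
Product: 2 1-bromo-3,5-bis(methoxymethoxy)benzene
Conditions: MOMCl, iPr2NEt, CH2Cl2, 0 °C to rt
Reagents that add atoms: chloromethyl methyl ether, COCCl
Why: O-alkylation of both phenols (methoxymethyl ether formation) with an amine base; the aryl bromide is inert, and the acetals then withstand base, organolithium, borane, hydrogenation and buffered oxidation.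

Step 2
Reactants: 2 1-bromo-3,5-bis(methoxymethoxy)benzene; 3 7-bromohept-1-ene
Product: 5 1-(7-bromoheptyl)-3,5-bis(methoxymethoxy)benzene, via 9-(7-bromoheptyl)-9-BBN 4 (not isolated)
Conditions: 3, 9-BBN, THF, 0 °C to rt; then 2, PdCl2(dppf) (5 mol %), K3PO4·H2O, DMF/THF, 50 °C
Reagents that add atoms: none
Why: 9-BBN hydroborates the terminal alkene at C1 without touching the primary bromide, and the B-alkyl Suzuki–Miyaura coupling joins the primary alkyl group to the aryl bromide. Zerovalent palladium on dppf inserts into the aryl C–Br bond far faster than into an unactivated alkyl C–Br bond, and phosphate is too weak a nucleophile to displace the bromide at 50 °C.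

Step 3
Reactants: 5 1-(7-bromoheptyl)-3,5-bis(methoxymethoxy)benzene; 6 prop-2-yn-1-ol
Product: 8 10-[3,5-bis(methoxymethoxy)phenyl]dec-2-yn-1-ol, via dilithiated prop-2-yn-1-ol 7 (not isolated)
Conditions: 6 (3 equiv), n-BuLi (5.8 equiv), THF/DMPU, −78 to 0 °C; then 5, 0 °C to rt; H2O
Reagents that add atoms: none
Why: Alkylation of a lithium acetylide by a primary bromide (SN2) in a dipolar cosolvent; in the dianion the acetylide carbon is much more nucleophilic than the alkoxide. Slightly less than two equivalents of n-BuLi per propargyl alcohol leaves no free alkyllithium to metalate the arene between the acetal oxygens or to exchange the bromide.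

Step 4
Reactants: 8 10-[3,5-bis(methoxymethoxy)phenyl]dec-2-yn-1-ol
Product: 9 1-(10-bromodec-8-yn-1-yl)-3,5-bis(methoxymethoxy)benzene
Conditions: CBr4, PPh3, CH2Cl2, 0 °C
Reagents that add atoms: carbon tetrabromide, BrC(Br)(Br)Br
Why: Appel reaction; the primary propargylic alcohol is converted to the bromide under neutral conditions that the acetals tolerate, and substitution at the unhindered carbon should proceed without allenic rearrangement.

Step 5
Reactants: 9 1-(10-bromodec-8-yn-1-yl)-3,5-bis(methoxymethoxy)benzene; 10 hex-5-yn-1-ol
Product: 11 16-[3,5-bis(methoxymethoxy)phenyl]hexadeca-5,8-diyn-1-ol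
Conditions: CuI, NaI, Cs2CO3, DMF, rt
Reagents that add atoms: none
Why: Copper-mediated coupling of a terminal alkyne with a propargylic halide: the copper acetylide of 10 displaces the halide (iodide after exchange with NaI) at the primary carbon, forming C10'–C11' and the 1,4-diyne. The mild carbonate base should leave the free hydroxyl unalkylated and the doubly propargylic methylene unisomerised.

Step 6
Reactants: 11 16-[3,5-bis(methoxymethoxy)phenyl]hexadeca-5,8-diyn-1-ol
Product: 12 (5Z,8Z)-16-[3,5-bis(methoxymethoxy)phenyl]hexadeca-5,8-dien-1-ol
Conditions: H2 (1 atm), Ni(OAc)2·4H2O, NaBH4, ethylenediamine, EtOH, rt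
Reagents that add atoms: none
Why: cis-Semi-hydrogenation of both alkynes on P-2 nickel boride (Ni2B) poisoned with ethylenediamine; syn delivery of hydrogen from the metal surface sets both Z geometries at once, and the amine-poisoned catalyst binds alkenes too weakly to reduce or isomerise them.

Step 7
Reactants: 12 (5Z,8Z)-16-[3,5-bis(methoxymethoxy)phenyl]hexadeca-5,8-dien-1-ol
Product: 13 (5Z,8Z)-16-[3,5-bis(methoxymethoxy)phenyl]hexadeca-5,8-dienal
Conditions: Dess–Martin periodinane, NaHCO3, CH2Cl2, 0 °C to rt
Reagents that add atoms: none
Why: Dess–Martin oxidation of the primary alcohol stops at the aldehyde under buffered, metal-free conditions, so the skipped diene and the acetals are untouched; the aldehyde has no α-stereocentre and is used directly.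

Step 8
Reactants: 13 (5Z,8Z)-16-[3,5-bis(methoxymethoxy)phenyl]hexadeca-5,8-dienal; 14 dimethylzinc
Product: 15 (2S,6Z,9Z)-17-[3,5-bis(methoxymethoxy)phenyl]heptadeca-6,9-dien-2-ol
Conditions: Me2Zn (3 equiv), Ti(OiPr)4 (1.2 equiv), (1R,2R)-N,N'-(cyclohexane-1,2-diyl)bis(trifluoromethanesulfonamide) (10 mol %), toluene, −20 to 0 °C; aq. NH4Cl
Reagents that add atoms: none
Why: Ti(OiPr)4 and the bis(triflamide) form a chiral bis(sulfonamido)titanium diisopropoxide, a strong Lewis acid of tetravalent titanium that binds the carbonyl oxygen of 13, while Me2Zn exchanges with Ti(OiPr)4 to give the methyl-transferring titanium and zinc species. Methyl is passed inside the C2-symmetric pocket to the Si face of the aldehyde, which forms the C16'–C17' bond and, after the alkoxide is handed to the excess Ti(OiPr)4 and hydrolysed, the S carbinol. The closest known reaction type is the Ti(OiPr)4/chiral bis(sulfonamide)-catalysed addition of dialkylzinc reagents to unbranched aliphatic aldehydes. No ring is closed. The new stereocentre C16' is controlled only by the absolute configuration of the (1R,2R) ligand, because 13 has no stereocentre and no heteroatom near the carbonyl that could chelate or bias either face. The step needs enantiofacial selectivity alone, and this is secured by ligand acceleration: Me2Zn does not add to aldehydes on its own at these temperatures, so the only racemic pathway is the slower ligand-free titanium one, which low temperature and 10 mol % of the electron-poor triflamide ligand should outrun. The Z alkenes, the doubly allylic C10' methylene and the methoxymethyl ethers do not react with Me2Zn or with the mild Lewis acid. Because methyl is transferred more slowly than higher alkyl groups, an excess of Me2Zn and more than one equivalent of Ti(OiPr)4 are used.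

Step 9
Reactants: 15 (2S,6Z,9Z)-17-[3,5-bis(methoxymethoxy)phenyl]heptadeca-6,9-dien-2-ol
Product: 16 hansfordiol D, 5-[(8Z,11Z,16S)-16-hydroxyheptadeca-8,11-dien-1-yl]benzene-1,3-diol
Conditions: HCl, MeOH, rt
Reagents that add atoms: none
Why: Acid-catalysed acetal exchange (methanolysis) of the two aryl methoxymethyl ethers, with methanol trapping the methoxymethyl cation; under dilute acid at room temperature the secondary carbinol does not ionise and the Z,Z-skipped diene should not migrate, so C16' stays S.

## Compound list

1 | 5-bromobenzene-1,3-diol | Oc1cc(O)cc(Br)c1 | starting material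
2 | 1-bromo-3,5-bis(methoxymethoxy)benzene | COCOc1cc(Br)cc(OCOC)c1 | intermediate
3 | 7-bromohept-1-ene | C=CCCCCCBr | starting material
4 | 9-(7-bromoheptyl)-9-borabicyclo[3.3.1]nonane | BrCCCCCCCB1C2CCCC1CCC2 | intermediate
5 | 1-(7-bromoheptyl)-3,5-bis(methoxymethoxy)benzene | BrCCCCCCCc1cc(OCOC)cc(OCOC)c1 | intermediate
6 | prop-2-yn-1-ol | C#CCO | starting material
7 | dilithium salt of prop-2-yn-1-ol (lithium 3-lithioprop-2-yn-1-olate) | [Li]C#CCO[Li] | intermediate
8 | 10-[3,5-bis(methoxymethoxy)phenyl]dec-2-yn-1-ol | OCC#CCCCCCCCc1cc(OCOC)cc(OCOC)c1 | intermediate
9 | 1-(10-bromodec-8-yn-1-yl)-3,5-bis(methoxymethoxy)benzene | BrCC#CCCCCCCCc1cc(OCOC)cc(OCOC)c1 | intermediate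
10 | hex-5-yn-1-ol | C#CCCCCO | starting material
11 | 16-[3,5-bis(methoxymethoxy)phenyl]hexadeca-5,8-diyn-1-ol | OCCCCC#CCC#CCCCCCCCc1cc(OCOC)cc(OCOC)c1 | intermediate
12 | (5Z,8Z)-16-[3,5-bis(methoxymethoxy)phenyl]hexadeca-5,8-dien-1-ol | OCCCC/C=C\C/C=C\CCCCCCCc1cc(OCOC)cc(OCOC)c1 | intermediate
13 | (5Z,8Z)-16-[3,5-bis(methoxymethoxy)phenyl]hexadeca-5,8-dienal | O=CCCC/C=C\C/C=C\CCCCCCCc1cc(OCOC)cc(OCOC)c1 | intermediate
14 | dimethylzinc | C[Zn]C | starting material
15 | (2S,6Z,9Z)-17-[3,5-bis(methoxymethoxy)phenyl]heptadeca-6,9-dien-2-ol | C[C@H](O)CCC/C=C\C/C=C\CCCCCCCc1cc(OCOC)cc(OCOC)c1 | intermediate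
16 | hansfordiol D, 5-[(8Z,11Z,16S)-16-hydroxyheptadeca-8,11-dien-1-yl]benzene-1,3-diol | C[C@H](O)CCC/C=C\C/C=C\CCCCCCCc1cc(O)cc(O)c1 | target

## Step count and risk

Total step count: 9. Longest linear sequence: 9 steps (1 to 16); compounds 3, 6, 10 and 14 are purchased and enter directly.

**Step 8 (key step).** The most likely failure is incomplete enantiofacial discrimination combined with slow methyl transfer. Methyl moves from zinc and titanium more slowly than higher alkyl groups, so conversion may stall, and the ligand-free titanium pathway may then contribute racemic product. The unbranched aldehyde also offers little steric differentiation, and long exposure to the Lewis acid invites aldol self-condensation.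

Fallback, setting out from 13: addition of MeMgBr in THF at −78 °C would give racemic (6Z,9Z)-17-[3,5-bis(methoxymethoxy)phenyl]heptadeca-6,9-dien-2-ol F1. Kinetic resolution of this alcohol with immobilised lipase B from Candida antarctica and vinyl acetate in hexane should acetylate the R enantiomer, in line with the usual preference of this enzyme for methyl carbinols, giving (2R,6Z,9Z)-17-[3,5-bis(methoxymethoxy)phenyl]heptadeca-6,9-dien-2-yl acetate F2. The unreacted S alcohol is separated by chromatography, and the route is rejoined at 15. Half of the material is given up at a late stage.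

**Step 2.** The most likely failure is loss of the primary bromide during the coupling, by substitution or elimination under the basic conditions, together with β-hydride elimination or protodeboronation of the alkyl partner, which returns reduced or isomerised chain fragments.

Fallback, setting out from 2: Sonogashira coupling with hept-6-yn-1-ol (Pd(PPh3)2Cl2, CuI, Et3N, 70 °C) would give 7-[3,5-bis(methoxymethoxy)phenyl]hept-6-yn-1-ol F3. Full hydrogenation (H2, Pd/C, EtOAc) would give 7-[3,5-bis(methoxymethoxy)phenyl]heptan-1-ol F4. An Appel reaction (CBr4, PPh3, CH2Cl2) returns to the route at 5.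

**Step 6.** The most likely failure is over-reduction or incomplete reduction of one of the two alkynes, together with positional or geometrical isomerisation at the doubly allylic C10' on the metal surface. Either gives mixtures of closely related alkenes that are hard to separate.

Fallback, setting out from 5 and replacing steps 3 to 6 by a Wittig construction of the C11'=C12' alkene, which also avoids the diyne coupling of step 5: but-3-yn-1-ol would be converted with two equivalents of n-BuLi in THF/DMPU into dilithiated but-3-yn-1-ol F5, which is alkylated by 5 to give 11-[3,5-bis(methoxymethoxy)phenyl]undec-3-yn-1-ol F6. Semi-hydrogenation of this single, isolated alkyne on P-2 nickel boride (Ni2B) should give (3Z)-11-[3,5-bis(methoxymethoxy)phenyl]undec-3-en-1-ol F7, which can be purified before it is committed. Treatment with I2, PPh3 and imidazole would give 1-[(8Z)-11-iodoundec-8-en-1-yl]-3,5-bis(methoxymethoxy)benzene F8, and PPh3 in refluxing MeCN would convert it into [(3Z)-11-[3,5-bis(methoxymethoxy)phenyl]undec-3-en-1-yl]triphenylphosphonium iodide F9. NaHMDS in THF at −78 °C would give [(3Z)-11-[3,5-bis(methoxymethoxy)phenyl]undec-3-en-1-ylidene]triphenylphosphorane F10, whose salt-free Z-selective Wittig reaction with methyl 5-oxopentanoate should give methyl (5Z,8Z)-16-[3,5-bis(methoxymethoxy)phenyl]hexadeca-5,8-dienoate F11. Reduction with excess DIBAL-H (THF, −78 to 0 °C) rejoins the route at 12.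

## Further compounds

F1 | step 8 | (6Z,9Z)-17-[3,5-bis(methoxymethoxy)phenyl]heptadeca-6,9-dien-2-ol, racemic | CC(O)CCC/C=C\C/C=C\CCCCCCCc1cc(OCOC)cc(OCOC)c1
F2 | step 8 | (2R,6Z,9Z)-17-[3,5-bis(methoxymethoxy)phenyl]heptadeca-6,9-dien-2-yl acetate | C[C@@H](OC(C)=O)CCC/C=C\C/C=C\CCCCCCCc1cc(OCOC)cc(OCOC)c1
F3 | step 2 | 7-[3,5-bis(methoxymethoxy)phenyl]hept-6-yn-1-ol | OCCCCCC#Cc1cc(OCOC)cc(OCOC)c1
F4 | step 2 | 7-[3,5-bis(methoxymethoxy)phenyl]heptan-1-ol | OCCCCCCCc1cc(OCOC)cc(OCOC)c1
F5 | step 6 | dilithiated but-3-yn-1-ol (lithium 4-lithiobut-3-yn-1-olate) | [Li]C#CCCO[Li]
F6 | step 6 | 11-[3,5-bis(methoxymethoxy)phenyl]undec-3-yn-1-ol | OCCC#CCCCCCCCc1cc(OCOC)cc(OCOC)c1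
F7 | step 6 | (3Z)-11-[3,5-bis(methoxymethoxy)phenyl]undec-3-en-1-ol | OCC/C=C\CCCCCCCc1cc(OCOC)cc(OCOC)c1
F8 | step 6 | 1-[(8Z)-11-iodoundec-8-en-1-yl]-3,5-bis(methoxymethoxy)benzene | ICC/C=C\CCCCCCCc1cc(OCOC)cc(OCOC)c1
F9 | step 6 | [(3Z)-11-[3,5-bis(methoxymethoxy)phenyl]undec-3-en-1-yl]triphenylphosphonium iodide | [I-].c1ccccc1[P+](c1ccccc1)(c1ccccc1)CC/C=C\CCCCCCCc1cc(OCOC)cc(OCOC)c1
F10 | step 6 | [(3Z)-11-[3,5-bis(methoxymethoxy)phenyl]undec-3-en-1-ylidene]triphenylphosphorane | c1ccccc1P(c1ccccc1)(c1ccccc1)=CC/C=C\CCCCCCCc1cc(OCOC)cc(OCOC)c1
F11 | step 6 | methyl (5Z,8Z)-16-[3,5-bis(methoxymethoxy)phenyl]hexadeca-5,8-dienoate | COC(=O)CCC/C=C\C/C=C\CCCCCCCc1cc(OCOC)cc(OCOC)c1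
A1 | alternative 1 | methyl 2,4-dihydroxy-6-[(8Z,11Z,16S)-16-(tert-butyldimethylsilyloxy)heptadeca-8,11-dienyl]benzoate | C[C@H](O[Si](C)(C)C(C)(C)C)CCC/C=C\C/C=C\CCCCCCCc1cc(O)cc(O)c1C(=O)OC
A2 | alternative 1 | methyl (15Z,18Z,23S)-23-(tert-butyldimethylsilyloxy)-3,5,7-trioxotetracosa-15,18-dienoate | C[C@H](O[Si](C)(C)C(C)(C)C)CCC/C=C\C/C=C\CCCCCCCC(=O)CC(=O)CC(=O)CC(=O)OC
A3 | alternative 2 | tert-butyl{[(2S,6Z,9Z)-17-[3,5-bis(methoxymethoxy)phenyl]heptadeca-6,9-dien-2-yl]oxy}dimethylsilane | C[C@H](O[Si](C)(C)C(C)(C)C)CCC/C=C\C/C=C\CCCCCCCc1cc(OCOC)cc(OCOC)c1
A4 | alternative 2 | 1,3-dioxoisoindolin-2-yl 5-[3,5-bis(methoxymethoxy)phenyl]pentanoate | COCOc1cc(CCCCC(=O)ON2C(=O)c3ccccc3C2=O)cc(OCOC)c1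
A5 | alternative 2 | 1,3-dioxoisoindolin-2-yl (5Z,8Z,13S)-13-(tert-butyldimethylsilyloxy)tetradeca-5,8-dienoate | C[C@H](O[Si](C)(C)C(C)(C)C)CCC/C=C\C/C=C\CCCC(=O)ON1C(=O)c2ccccc2C1=O
A6 | alternative 3 | 3-[(8Z,11Z,16S)-16-(tert-butyldimethylsilyloxy)heptadeca-8,11-dienyl]-5-(triisopropylsilyloxy)phenol | C[C@H](O[Si](C)(C)C(C)(C)C)CCC/C=C\C/C=C\CCCCCCCc1cc(O)cc(O[Si](C(C)C)(C(C)C)C(C)C)c1
A7 | alternative 3 | 3-[(8Z,11Z,16S)-16-(tert-butyldimethylsilyloxy)heptadeca-8,11-dien-1-yl]cyclobut-2-en-1-one | C[C@H](O[Si](C)(C)C(C)(C)C)CCC/C=C\C/C=C\CCCCCCCC1=CC(=O)C1
A8 | alternative 3 | (triisopropylsilyloxy)acetylene | C#CO[Si](C(C)C)(C(C)C)C(C)C
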